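## Retrosynthetic overview
- The target is a 7-oxabicyclo[4.1.0]heptenone: an acetate at C1, a methyl enone, and a farnesyl-bearing epoxide carbon. It comes from 1,2-reduction and acetylation of epoxy-enedione **11**, with the C1–OH set syn to the epoxide.
- **11** comes from enantioselective nucleophilic epoxidation of 2-farnesyl-5-methylbenzoquinone **10**, which sets C5 and C6. The epoxide is the only new ring, formed in step 8 after the aromatic ring has been carried through as the quinone.
- **Key radical disconnection:** ring C5–C1′ of **10**. A photo-oxidatively generated (E,E)-farnesyl radical from allylsilane **7** adds to toluquinone **9**, which is made from o-cresol.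
- **7** comes from Pd-catalysed Kumada coupling of (E)-vinyl iodide **6**, itself from Zr-catalysed carboalumination of enyne **5**. **5** comes from acetylide alkylation of Julia–Johnson (E)-homoallylic bromide **4**, which is made from cyclopropyl methyl ketone and a homoprenyl Grignard.

Assumption: the 2,5-regioisomer from the radical step and the farnesyl-alkene epoxide from step 8 are the isolable major products, and each is separated from its regioisomer by chromatography.

## Route

**Step 1**
Reactants: **1** cyclopropyl methyl ketone; **2** 5-bromo-2-methylpent-2-ene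
Product: **3** 2-cyclopropyl-6-methylhept-5-en-2-ol
Conditions: (a) Mg, THF, reflux, to make the Grignard from **2**; (b) add **1**, 0 °C→rt; aq. NH4Cl
Reagents that add atoms: none
Why: Grignard 1,2-addition to the ketone gives the tertiary cyclopropylcarbinol needed for the Julia–Johnson rearrangement.

**Step 2**
Reactants: **3**
Product: **4** (E)-1-bromo-4,8-dimethylnona-3,7-diene
Conditions: 48% aq. HBr, ZnBr2 (cat.), CH2Cl2, 0 °C, 15 min
Reagents that add atoms: hydrogen bromide, Br
Why: Julia–Johnson cyclopropylcarbinyl-to-homoallyl ring opening delivers the trisubstituted alkene with E selectivity (about 95:5) through a chair-like cation. This sets the geometry of the C6′=C7′ alkene of the farnesyl chain.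

**Step 3**
Reactants: **4**
Product: **5** (E)-6,10-dimethylundeca-5,9-dien-1-yne
Conditions: LiC≡CH·H2NCH2CH2NH2, DMSO, rt
Reagents that add atoms: lithium acetylide–ethylenediamine complex, [Li+].[C-]#C
Why: SN2 alkylation of the acetylide at the primary bromide extends the chain by two carbons. The alkene geometry is untouched.

**Step 4**
Reactants: **5**
Product: **6** (1E,5E)-1-iodo-2,6,10-trimethylundeca-1,5,9-triene
Conditions: Me3Al, Cp2ZrCl2 (cat.), ClCH2CH2Cl, rt; then I2, THF, –30→0 °C
Reagents that add atoms: trimethylaluminium, C[Al](C)C; iodine, II
Why: Negishi Zr-catalysed carboalumination is a syn methylalumination of the terminal alkyne only, with the trisubstituted alkenes inert. Iodinolysis gives the (E)-trisubstituted vinyl iodide, which sets the C2′=C3′ alkene.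

**Step 5**
Reactants: **6**
Product: **7** trimethyl[(2E,6E)-3,7,11-trimethyldodeca-2,6,10-trien-1-yl]silane
Conditions: Me3SiCH2MgCl, Pd(PPh3)4 (5 mol%), THF, rt
Reagents that add atoms: (trimethylsilyl)methylmagnesium chloride, C[Si](C)(C)C[Mg]Cl
Why: Kumada–Corriu coupling of an alkenyl iodide with the silylmethyl Grignard gives an allylsilane with retention of alkene geometry. This installs C1′ and the radical precursor in a single step.

**Step 6**
Reactants: **8** o-cresol
Product: **9** 2-methyl-1,4-benzoquinone
Conditions: (KSO3)2NO (Fremy's salt, 2.2 equiv), aq. KH2PO4/acetone, rt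
Reagents that add atoms: Fremy's salt, [K+].[K+].[O]N(S(=O)(=O)[O-])S(=O)(=O)[O-]; water, O
Why: The Teuber oxidation of a phenol with a free para position gives the p-quinone.

**Step 7 (key radical step)**
Reactants: **7** farnesylsilane (1 equiv); **9** toluquinone (3 equiv)
Product: **10** 2-methyl-5-[(2E,6E)-3,7,11-trimethyldodeca-2,6,10-trien-1-yl]cyclohexa-2,5-diene-1,4-dione
Conditions: Mes-Acr+ ClO4– (2 mol%), MeCN, blue LEDs (450 nm), rt, 12 h; then MnO2, CH2Cl2, rt; separate the 2,6-isomer by chromatography
Reagents that add atoms: none
Why: Photo-oxidation of the allylsilane gives a radical cation that loses Me3Si+ to form the farnesyl radical. The radical adds through its unhindered primary terminus (C1′), so no branched product forms. It attacks C5 of toluquinone, the position β to the more electrophilic C1 carbonyl and remote from the methyl group. The hydroquinone adduct is then re-oxidised to the quinone.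
Proposed new method: Acridinium-photo-oxidative generation of a polyprenyl radical from an allylsilane and its Giese-type addition to a quinone, with tautomerisation and re-oxidation. The closest known reactions are photoredox or Minisci-type alkylation of quinones and photochemical allylation of quinones with allylsilanes or allylstannanes.

**Step 8**
Reactants: **10**
Product: **11** (1R,6S)-4-methyl-1-[(2E,6E)-3,7,11-trimethyldodeca-2,6,10-trien-1-yl]-7-oxabicyclo[4.1.0]hept-3-ene-2,5-dione
Conditions: 30% aq. H2O2 (1.1 equiv), aq. K2CO3, toluene, N-(9-anthracenylmethyl)cinchonidinium or -cinchoninium bromide (10 mol%, pseudo-enantiomer chosen for the (1R,6S) epoxide), 0 °C; separate the regioisomeric epoxide by chromatography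
Reagents that add atoms: hydrogen peroxide, OO
Why: Weitz–Scheffer nucleophilic epoxidation adds HOO– to C6–H, the carbon β to the C4 carbonyl. The resulting enolate closes onto the O–O bond, and the chiral ion pair selects the enone face, setting C5 and C6 together. The farnesyl alkenes are inert to nucleophilic peroxide.
Proposed new method: Enantioselective phase-transfer epoxidation of a 2,5-dialkylbenzoquinone at the farnesyl-bearing alkene. The closest known reactions are cinchona-PTC epoxidation of 2-methyl-1,4-naphthoquinone and of enones. Selectivity between the two ring alkenes is moderate and is handled by chromatography.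

**Step 9**
Reactants: **11**
Product: **12** (1R,5R,6R)-5-hydroxy-4-methyl-1-[(2E,6E)-3,7,11-trimethyldodeca-2,6,10-trien-1-yl]-7-oxabicyclo[4.1.0]hept-3-en-2-one
Conditions: NaBH4 (1.0 equiv), CeCl3·7H2O, MeOH/CH2Cl2, –78 °C
Reagents that add atoms: none
Why: Luche 1,2-reduction leaves the C=C bonds and the epoxide intact. The C1 carbonyl is less hindered than C4, which is flanked by the quaternary epoxide carbon. Hydride is delivered anti to the epoxide oxygen, so the new carbinol (C1) is syn to the epoxide, as in the target.

**Step 10**
Reactants: **12**
Product: **13** target, (1R,2R,6R)-3-methyl-5-oxo-6-[(2E,6E)-3,7,11-trimethyldodeca-2,6,10-trien-1-yl]-7-oxabicyclo[4.1.0]hept-3-en-2-yl acetate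
Conditions: Ac2O, pyridine, DMAP (cat.), CH2Cl2, 0 °C
Reagents that add atoms: acetic anhydride, CC(=O)OC(C)=O
Why: Standard O-acylation of the secondary allylic alcohol under non-acidic conditions keeps the epoxide intact. No stereocentre is touched.

## Compound list
1 | cyclopropyl methyl ketone | CC(=O)C1CC1 | starting material
2 | 5-bromo-2-methylpent-2-ene | CC(C)=CCCBr | starting material
3 | 2-cyclopropyl-6-methylhept-5-en-2-ol | CC(C)=CCCC(C)(O)C1CC1 | intermediate
4 | (E)-1-bromo-4,8-dimethylnona-3,7-diene | BrCC/C=C(\C)CCC=C(C)C | intermediate
5 | (E)-6,10-dimethylundeca-5,9-dien-1-yne | C#CCC/C=C(\C)CCC=C(C)C | intermediate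
6 | (1E,5E)-1-iodo-2,6,10-trimethylundeca-1,5,9-triene | I/C=C(\C)CC/C=C(\C)CCC=C(C)C | intermediate
7 | (2E,6E)-farnesyl trimethylsilane | C[Si](C)(C)C/C=C(\C)CC/C=C(\C)CCC=C(C)C | intermediate
8 | o-cresol | Cc1ccccc1O | starting material
9 | 2-methyl-1,4-benzoquinone | CC1=CC(=O)C=CC1=O | intermediate
10 | 2-farnesyl-5-methyl-1,4-benzoquinone | CC1=CC(=O)C(C/C=C(\C)CC/C=C(\C)CCC=C(C)C)=CC1=O | intermediate
11 | epoxy-enedione (1R,6S) | O=C1C(C)=CC(=O)[C@]2(C/C=C(\C)CC/C=C(\C)CCC=C(C)C)O[C@H]12 | intermediate
12 | epoxy-enone alcohol (1R,5R,6R) | O[C@@H]1C(C)=CC(=O)[C@]2(C/C=C(\C)CC/C=C(\C)CCC=C(C)C)O[C@H]12 | intermediate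
13 | target acetate | CC(=O)O[C@@H]1C(C)=CC(=O)[C@]2(C/C=C(\C)CC/C=C(\C)CCC=C(C)C)O[C@H]12 | target

## Totals
Total steps: 10. Longest linear sequence: 9 (steps 1–5, then 7–10).

## Three steps most likely to fail
1. **Step 7 (radical farnesylation).** The risks are regioisomers (2,5- vs 2,6-), competing Paternò–Büchi or HAT chemistry on the polyene, and E/Z scrambling of the allyl radical.
   Fallback: change to an ionic, regio-defined ring construction. Farnesylate 4-methoxy-3-methylphenol ortho to OH (farnesol, BF3·OEt2), then oxidise with PIDA/MeOH to the quinone monoketal.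
2. **Step 8 (regio- and enantioselective epoxidation).** The methyl- and farnesyl-bearing alkenes are nearly equally reactive, and 2,5-dialkylquinone epoxidation has no direct precedent.
   Fallback: epoxidise 2-farnesylbenzoquinone with its unsubstituted alkene masked as the cyclopentadiene Diels–Alder adduct. Then do the retro-Diels–Alder and install the methyl group by radical methylation of the remaining enedione alkene.
3. **Step 9 (regio- and diastereoselective reduction).** The C1 and C4 carbonyls are similar, and hydride may attack anti to the farnesyl side.
   Fallback: reduce with a ketoreductase panel or Noyori transfer hydrogenation. Alternatively, oxidise any wrong epimer with Dess–Martin periodinane and redo the reduction, or invert it by Mitsunobu with p-nitrobenzoic acid followed by hydrolysis.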